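**Strategy.** The route rests on disconnection of the C4–C5 bond (germacrane numbering: carbocycle C1–C10, lactone C6/C7/C11/C12, ester carbon C14, exo-methylene C15). The last step is an intramolecular Nozaki–Hiyama–Kishi reaction that closes the ten-membered carbocycle onto the preformed trans-fused α-methylene-γ-lactone. In the same operation it creates the C5 carbinol stereocentre and the C4(=C15H2)–C5H(OH) 2-methylene-1-ol unit next to lactone carbon C6, which is the feature the step exploits. Its precursor is the open-chain 2-iodoalkene aldehyde 22, which already carries the lactone, the C8 angelate and the (E)-C1=C10 enoate. It is assembled from an (S)-butenolide by conjugate vinylation/α-methylenation and an allylboration with a secondary 2-(methoxycarbonyl)allylboronate.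

Key step: step 14

Assumption: compounds 1, 4, 8 and 18 are taken as commercial; atom labels C1–C15 refer to the germacrane numbering given above.

Step 1
Reactants: 1 pent-4-yn-1-ol
Product: 2 4-iodopent-4-en-1-ol
Conditions: NaI, TMSCl, H2O, MeCN, rt
Reagents that add atoms: sodium iodide, [Na+].[I-]
Why: Markovnikov hydroiodination of the terminal alkyne by HI generated in situ gives the 2-iodoalk-1-ene; no stereocentre is formed.

Step 2
Reactants: 2 4-iodopent-4-en-1-ol
Product: 3 4-iodopent-4-enal
Conditions: Dess–Martin periodinane, CH2Cl2, 0 °C → rt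
Reagents that add atoms: none
Why: Dess–Martin oxidation stops at the aldehyde and leaves the alkenyl iodide untouched.

Step 3
Reactants: 3 4-iodopent-4-enal; 4 methyl acrylate
Product: 5 methyl 3-hydroxy-6-iodo-2-methylidenehept-6-enoate (racemic)
Conditions: DABCO, neat methyl acrylate (excess), rt, several days
Reagents that add atoms: none
Why: Morita–Baylis–Hillman reaction of an unhindered aliphatic aldehyde; the carbinol centre is racemic and is erased in step 4.

Step 4
Reactants: 5 methyl 3-hydroxy-6-iodo-2-methylidenehept-6-enoate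
Product: 6 methyl (2Z)-2-(bromomethyl)-6-iodohepta-2,6-dienoate
Conditions: NBS, Me2S, CH2Cl2, 0 °C → rt
Reagents that add atoms: N-bromosuccinimide, O=C1CCC(=O)N1Br
Why: Corey–Kim-type activation of the Baylis–Hillman alcohol and SN2′ delivery of bromide give the thermodynamically preferred (Z)-2-(bromomethyl)enoate.

Step 5
Reactants: 6 methyl (2Z)-2-(bromomethyl)-6-iodohepta-2,6-dienoate
Product: 7 methyl 6-iodo-2-methylidene-3-(4,4,5,5-tetramethyl-1,3,2-dioxaborolan-2-yl)hept-6-enoate (racemic secondary allylboronate)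
Conditions: B2pin2 (0.9 equiv), CuCl, KOAc, LiCl, DMF, 0 °C → rt
Reagents that add atoms: bis(pinacolato)diboron, CC1(C)OB(OC1(C)C)B1OC(C)(C)C(C)(C)O1
Why: Copper-mediated allylic borylation (formal SN2′): the borylcopper delivers boron to the enoate β-carbon and bromide leaves from the copper enolate, which should give the secondary allylboronate; B2pin2 is kept limiting and the temperature low so that the acrylate product and the alkenyl iodide are not borylated.

Step 6
Reactants: 8 (5S)-5-(hydroxymethyl)furan-2(5H)-one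
Product: 9 (5S)-5-({[tert-butyl(dimethyl)silyl]oxy}methyl)furan-2(5H)-one
Conditions: TBSCl, imidazole, DMF, 0 °C → rt
Reagents that add atoms: tert-butyldimethylsilyl chloride, CC(C)(C)[Si](C)(C)Cl
Why: Standard silylation of the primary alcohol; the stereocentre (C6 of the target) comes from the chiral pool.

Step 7
Reactants: 9 (5S)-5-({[tert-butyl(dimethyl)silyl]oxy}methyl)furan-2(5H)-one
Product: 11 (4S,5S)-5-({[tert-butyl(dimethyl)silyl]oxy}methyl)-3-[(dimethylamino)methyl]-4-ethenyloxolan-2-one (C3 epimers), via silyl ketene acetal 10 (not isolated)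
Conditions: CH2=CHMgBr, CuBr·SMe2 (cat.), TMSCl, THF, −78 °C; then Eschenmoser's salt, −78 °C → rt
Reagents that add atoms: vinylmagnesium bromide, C=C[Mg]Br; Eschenmoser's salt (N,N-dimethylmethyleneiminium iodide), C=[N+](C)C.[I-]
Why: Copper-catalysed conjugate addition occurs anti to the silyloxymethyl group and so sets C7 trans to C6; the silyl ketene acetal is then intercepted in a Mannich reaction (the C11 centre so formed is removed in step 8).

Step 8
Reactants: 11 Mannich base
Product: 13 (4S,5S)-5-({[tert-butyl(dimethyl)silyl]oxy}methyl)-4-ethenyl-3-methylideneoxolan-2-one, via ammonium iodide 12 (not isolated)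
Conditions: MeI, MeOH, rt; then aq. NaHCO3, CH2Cl2, rt
Reagents that add atoms: none
Why: Quaternisation followed by E1cB (Hofmann-type) loss of trimethylamine unveils the α-methylene lactone.

Step 9
Reactants: 13 (4S,5S)-5-({[tert-butyl(dimethyl)silyl]oxy}methyl)-4-ethenyl-3-methylideneoxolan-2-one
Product: 15 (2S,3S)-2-({[tert-butyl(dimethyl)silyl]oxy}methyl)-4-methylidene-5-oxooxolane-3-carbaldehyde, via secondary ozonide 14 (not isolated)
Conditions: O3 (1 equiv, Sudan Red 7B end-point), CH2Cl2, −78 °C; then PPh3, −78 °C → 0 °C; used crude at once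
Reagents that add atoms: ozone, [O-][O+]=O
Why: Ozonolysis should take the isolated, more electron-rich vinyl group before the conjugated methylene, and the neutral reductive work-up is chosen to preserve the epimerisable, isomerisation-prone C7 centre.

Step 10
Reactants: 15 aldehyde; 7 racemic secondary allylboronate (2.5 equiv)
Product: 17 methyl (2E)-2-[(2R)-2-hydroxy-2-{(2S,3R)-2-({[tert-butyl(dimethyl)silyl]oxy}methyl)-4-methylidene-5-oxooxolan-3-yl}ethyl]-6-iodohepta-2,6-dienoate, via pinacol borate 16 (not isolated)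
Conditions: Sc(OTf)3 (10 mol%), CH2Cl2, −78 → −40 °C; cold aq. NaHCO3 quench
Reagents that add atoms: none
Why: Lewis-acid-accelerated allylboration of a 2-(alkoxycarbonyl)allylboronate through a closed chair (Zimmerman–Traxler) transition state: C9 attacks C8 with allylic transposition and the substituent on the boron-bearing carbon sits pseudo-axial (avoiding A1,2 strain with CO2Me), which gives the (E)-C1=C10 enoate and ties the configuration of that carbon to the aldehyde face so that (R)-7 delivers 8R; the chiral aldehyde is expected to select (R)-7 from the excess racemate by Felkin–Anh attack anti to the C7–C11(sp2) bond (1,3-anti to the C6–O bond), a bias that is probably modest.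

Step 11
Reactants: 17 C8 alcohol; 18 angelic acid
Product: 20 methyl (2E)-2-[(2R)-2-{[(2Z)-2-methylbut-2-enoyl]oxy}-2-{(2S,3R)-2-({[tert-butyl(dimethyl)silyl]oxy}methyl)-4-methylidene-5-oxooxolan-3-yl}ethyl]-6-iodohepta-2,6-dienoate, via mixed anhydride 19 (not isolated)
Conditions: 18, 2,4,6-trichlorobenzoyl chloride, Et3N, toluene, rt; then 17, toluene, 75 °C (no DMAP)
Reagents that add atoms: none
Why: Yamaguchi-type esterification through the trichlorobenzoyl mixed anhydride acylates the hindered alcohol with retention at C8 and is the usual way to avoid Z→E isomerisation of the angeloyl group; it also blocks lactonisation of O8 onto C14 or C12.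

Step 12
Reactants: 20 silyl ether
Product: 21 methyl (2E)-2-[(2R)-2-{[(2Z)-2-methylbut-2-enoyl]oxy}-2-[(2S,3R)-2-(hydroxymethyl)-4-methylidene-5-oxooxolan-3-yl]ethyl]-6-iodohepta-2,6-dienoate
Conditions: HF·pyridine, pyridine, THF, 0 °C → rt
Reagents that add atoms: none
Why: Buffered fluoride cleaves the primary TBS ether without touching the angelate, the methyl ester, the lactone or the alkenyl iodide.

Step 13
Reactants: 21 primary alcohol
Product: 22 methyl (2E)-2-[(2R)-2-{[(2Z)-2-methylbut-2-enoyl]oxy}-2-[(2S,3R)-2-formyl-4-methylidene-5-oxooxolan-3-yl]ethyl]-6-iodohepta-2,6-dienoate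
Conditions: Dess–Martin periodinane, CH2Cl2, 0 °C → rt; used crude
Reagents that add atoms: none
Why: Dess–Martin oxidation under near-neutral conditions gives the α-acyloxy aldehyde without epimerising C6.

Step 14
Reactants: 22 iodoalkene aldehyde
Product: 25 CNP0163095.1 (target), via alkenylchromium(III) species 23 (not isolated), via chromium(III) alkoxide 24 (not isolated)
Conditions: CrCl2 (10 equiv), NiCl2 (cat.), degassed DMSO/THF, rt, slow addition of 22 to ca. 2 mM; aqueous work-up
Reagents that add atoms: none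
Why: Ni(0), formed from NiCl2 by CrCl2, inserts into the C4–I bond and transmetallates to chromium to give alkenylchromium(III) 23, whose C4 adds to the C5 aldehyde through a Cr–O bound transition state to give alkoxide 24, hydrolysed on work-up. The closest known reaction type is the Nozaki–Hiyama–Kishi medium-ring and macrocyclisation of 2-iodoalk-1-enes onto aldehydes. The ten-membered carbocycle C1–C10 closes in 10-exo-trig mode by C4–C5 bond formation, while the lactone is already in place and stays untouched. The new stereocentre C5 is controlled by C6 of the trans-fused lactone: C4 should attack anti to the C6–O bond (Felkin–Anh alignment, no chelation by the acylated oxygen) and, being tethered through C7–C8, from the C7 side, which places the carbonyl oxygen over H-6 and leads to the 5,6-syn (5S) alcohol. Chemoselectivity for the aldehyde over the lactone, the two esters and the two Michael acceptors is secured by the aldehyde-specific reactivity of organochromium(III) species, and cyclisation over oligomerisation by high dilution and by the two turn elements (ring-cis C1=C10 enoate, trans-lactone). The facial selectivity is the least secure point and is addressed in the fallback.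

**Compound list**

1 | pent-4-yn-1-ol | C#CCCCO | starting material
2 | 4-iodopent-4-en-1-ol | C=C(I)CCCO | intermediate
3 | 4-iodopent-4-enal | C=C(I)CCC=O | intermediate
4 | methyl acrylate | C=CC(=O)OC | starting material
5 | methyl 3-hydroxy-6-iodo-2-methylidenehept-6-enoate (racemic) | C=C(I)CCC(O)C(=C)C(=O)OC | intermediate
6 | methyl (2Z)-2-(bromomethyl)-6-iodohepta-2,6-dienoate | BrC/C(C(=O)OC)=C\CCC(I)=C | intermediate
7 | methyl 6-iodo-2-methylidene-3-(4,4,5,5-tetramethyl-1,3,2-dioxaborolan-2-yl)hept-6-enoate (racemic) | C=C(I)CCC(B1OC(C)(C)C(C)(C)O1)C(=C)C(=O)OC | intermediate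
8 | (5S)-5-(hydroxymethyl)furan-2(5H)-one | OC[C@H]1OC(=O)C=C1 | starting material
9 | (5S)-5-({[tert-butyl(dimethyl)silyl]oxy}methyl)furan-2(5H)-one | CC(C)(C)[Si](C)(C)OC[C@H]1OC(=O)C=C1 | intermediate
10 | tert-butyl({(2S,3S)-3-ethenyl-5-[(trimethylsilyl)oxy]-2,3-dihydrofuran-2-yl}methoxy)dimethylsilane (silyl ketene acetal) | C1=C(O[Si](C)(C)C)O[C@H](CO[Si](C)(C)C(C)(C)C)[C@H]1C=C | intermediate
11 | (4S,5S)-5-({[tert-butyl(dimethyl)silyl]oxy}methyl)-3-[(dimethylamino)methyl]-4-ethenyloxolan-2-one (C3 not controlled, both epimers converge) | CN(C)CC1C(=O)O[C@H](CO[Si](C)(C)C(C)(C)C)[C@H]1C=C | intermediate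
12 | trimethylammonium iodide of 11 | C[N+](C)(C)CC1C(=O)O[C@H](CO[Si](C)(C)C(C)(C)C)[C@H]1C=C.[I-] | intermediate
13 | (4S,5S)-5-({[tert-butyl(dimethyl)silyl]oxy}methyl)-4-ethenyl-3-methylideneoxolan-2-one | C=C1C(=O)O[C@H](CO[Si](C)(C)C(C)(C)C)[C@H]1C=C | intermediate
14 | (4S,5S)-5-({[tert-butyl(dimethyl)silyl]oxy}methyl)-3-methylidene-4-(1,2,4-trioxolan-3-yl)oxolan-2-one (secondary ozonide) | C=C1C(=O)O[C@H](CO[Si](C)(C)C(C)(C)C)[C@H]1C2OCOO2 | intermediate
15 | (2S,3S)-2-({[tert-butyl(dimethyl)silyl]oxy}methyl)-4-methylidene-5-oxooxolane-3-carbaldehyde | C=C1C(=O)O[C@H](CO[Si](C)(C)C(C)(C)C)[C@H]1C=O | intermediate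
16 | pinacol borate of 17 (O8–Bpin) | C=C1C(=O)O[C@H](CO[Si](C)(C)C(C)(C)C)[C@H]1[C@H](OB2OC(C)(C)C(C)(C)O2)C/C(C(=O)OC)=C\CCC(I)=C | intermediate
17 | methyl (2E)-2-[(2R)-2-hydroxy-2-{(2S,3R)-2-({[tert-butyl(dimethyl)silyl]oxy}methyl)-4-methylidene-5-oxooxolan-3-yl}ethyl]-6-iodohepta-2,6-dienoate | C=C1C(=O)O[C@H](CO[Si](C)(C)C(C)(C)C)[C@H]1[C@H](O)C/C(C(=O)OC)=C\CCC(I)=C | intermediate
18 | angelic acid, (2Z)-2-methylbut-2-enoic acid | C/C=C(/C)C(=O)O | starting material
19 | (2Z)-2-methylbut-2-enoic 2,4,6-trichlorobenzoic anhydride | C/C=C(/C)C(=O)OC(=O)c1c(Cl)cc(Cl)cc1Cl | intermediate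
20 | C8 angelate of 17 (TBS ether) | C=C1C(=O)O[C@H](CO[Si](C)(C)C(C)(C)C)[C@H]1[C@H](OC(=O)/C(C)=C\C)C/C(C(=O)OC)=C\CCC(I)=C | intermediate
21 | methyl (2E)-2-[(2R)-2-{[(2Z)-2-methylbut-2-enoyl]oxy}-2-[(2S,3R)-2-(hydroxymethyl)-4-methylidene-5-oxooxolan-3-yl]ethyl]-6-iodohepta-2,6-dienoate | C=C1C(=O)O[C@H](CO)[C@H]1[C@H](OC(=O)/C(C)=C\C)C/C(C(=O)OC)=C\CCC(I)=C | intermediate
22 | methyl (2E)-2-[(2R)-2-{[(2Z)-2-methylbut-2-enoyl]oxy}-2-[(2S,3R)-2-formyl-4-methylidene-5-oxooxolan-3-yl]ethyl]-6-iodohepta-2,6-dienoate | C=C1C(=O)O[C@H](C=O)[C@H]1[C@H](OC(=O)/C(C)=C\C)C/C(C(=O)OC)=C\CCC(I)=C | intermediate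
23 | alkenylchromium(III) dichloride derived from 22 (Cr at C4) | C=C1C(=O)O[C@H](C=O)[C@H]1[C@H](OC(=O)/C(C)=C\C)C/C(C(=O)OC)=C\CCC(=C)[Cr](Cl)Cl | intermediate
24 | chromium(III) alkoxide of 25 (O5–CrCl2) | C=C1C(=O)O[C@H]2[C@H]1[C@H](OC(=O)/C(C)=C\C)C/C(C(=O)OC)=C\CCC(=C)[C@@H]2O[Cr](Cl)Cl | intermediate
25 | CNP0163095.1: methyl (5S,6S,7R,8R)-8-angeloyloxy-5-hydroxygermacra-1(10)E,4(15),11(13)-trien-12,6-olid-14-oate | C=C1C(=O)O[C@H]2[C@H]1[C@H](OC(=O)/C(C)=C\C)C/C(C(=O)OC)=C\CCC(=C)[C@@H]2O | target

**Step count and risks**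

Total step count: 14. Longest linear sequence: 10 steps (steps 1–5, then 10–14); 9 steps from butenolide 8.

The three steps most likely to fail:

Step 14 (key step). The ring closure may show poor facial selectivity at C5, because the tether-based model is not backed by a closely related case, and the wrong C5 epimer could dominate. The fallback sets out from 22 and comes back at 25. The same Ni/Cr cyclisation is run without regard to the C5 ratio. The undesired product forms as the 5-epi chromium alkoxide F1 and is isolated as the 5R alcohol F2. F2, together with any 25, is oxidised with Dess–Martin periodinane to the cross-conjugated C5 ketone F3. F3 is then reduced with (S)-Me-CBS and catecholborane, which should give the 5S alcohol 25 if the alkenyl group acts as the larger substituent, as is usual for enones. C5 is then set by reagent-controlled reduction rather than by the C–C bond formation.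

Step 10. The aldehyde may discriminate too weakly between the two enantiomers of 7, so that C8 epimers form; lactonisation of the free C8 alcohol is a further loss pathway. The fallback sets out from 15 (with 7) and comes back at 17. The allylboration is run to completion; the C8 epimer arises as the 8-epi pinacol borate F4 and is freed as the 8S alcohol F5. The mixture of F5 and 17 is oxidised with Dess–Martin periodinane to the C8 ketone F6. F6 is reduced at −78 °C with (S)-Me-CBS and catecholborane (ring carbon C7 as the large group, C9H2 as the small group) to give 17. C8 is then set by catalyst control.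

Step 9. Ozone may also attack the electron-poor methylene lactone, and the β,γ-unsaturated aldehyde may isomerise or epimerise at C7. The fallback sets out from 11 and comes back at 15. The Mannich base 11 is ozonised as its trifluoroacetate salt (TFA, CH2Cl2/MeOH, −78 °C), where the protonated amine is inert and no methylene lactone is present; this gives the ozonide trifluoroacetate F7. Me2S and a bicarbonate wash give the amino aldehyde F8. MeI then gives the methiodide F9, and brief treatment with NaHCO3 eliminates trimethylamine to give 15, which is used at once. This removes the chemoselectivity problem but not the lability of 15.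

Further compounds
F1 | step 14 | 5-epi chromium(III) alkoxide (5R) | C=C1C(=O)O[C@H]2[C@H]1[C@H](OC(=O)/C(C)=C\C)C/C(C(=O)OC)=C\CCC(=C)[C@H]2O[Cr](Cl)Cl
F2 | step 14 | 5-epi-25 (5R alcohol) | C=C1C(=O)O[C@H]2[C@H]1[C@H](OC(=O)/C(C)=C\C)C/C(C(=O)OC)=C\CCC(=C)[C@H]2O
F3 | step 14 | C5 ketone (4(15)-en-5-one) | C=C1C(=O)O[C@H]2[C@H]1[C@H](OC(=O)/C(C)=C\C)C/C(C(=O)OC)=C\CCC(=C)C2=O
F4 | step 10 | 8-epi pinacol borate (8S) | C=C1C(=O)O[C@H](CO[Si](C)(C)C(C)(C)C)[C@H]1[C@@H](OB2OC(C)(C)C(C)(C)O2)C/C(C(=O)OC)=C\CCC(I)=C
F5 | step 10 | 8-epi-17 (8S alcohol) | C=C1C(=O)O[C@H](CO[Si](C)(C)C(C)(C)C)[C@H]1[C@@H](O)C/C(C(=O)OC)=C\CCC(I)=C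
F6 | step 10 | C8 ketone | C=C1C(=O)O[C@H](CO[Si](C)(C)C(C)(C)C)[C@H]1C(=O)C/C(C(=O)OC)=C\CCC(I)=C
F7 | step 9 | secondary ozonide of 11, trifluoroacetate salt | C[NH+](C)CC1C(=O)O[C@H](CO[Si](C)(C)C(C)(C)C)[C@H]1C2OCOO2.[O-]C(=O)C(F)(F)F
F8 | step 9 | (2S,3S)-2-({[tert-butyl(dimethyl)silyl]oxy}methyl)-4-[(dimethylamino)methyl]-5-oxooxolane-3-carbaldehyde | CN(C)CC1C(=O)O[C@H](CO[Si](C)(C)C(C)(C)C)[C@H]1C=O
F9 | step 9 | trimethylammonium iodide of F8 | C[N+](C)(C)CC1C(=O)O[C@H](CO[Si](C)(C)C(C)(C)C)[C@H]1C=O.[I-]
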